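# Total synthesis of the target

**Retrosynthetic overview**
1. Target ⇐ late-stage chalcone formation (ortho-lithiation of the A-ring, then a Weinreb cinnamamide) ⇐ E-selective cross-metathesis of a C7'-vinyl tetrahydropyran with the (S)-homoallylic alcohol **6**.
2. The tetrahydropyran is an all-equatorial 2,6-cis THP-4-one, made by thermodynamic dehydrative oxa-cyclisation of a 1,5-diol-3-one. The C4 aryl comes from the ketone by aryl-cerium addition, then ionic deoxygenation with axial hydride delivery.
3. Key disconnection: an Et3B/O2 radical conjugate addition of the 1,3-dioxolan-2-yl radical to the β-carbon (C7') of the (S)-5-hydroxy-diarylheptenone **8**. The resulting α-keto radical is trapped as a boron enolate and undergoes aldol reaction with ArCHO. This forms C7'–C6' (radical) and C5–C6 (aldol) in one operation.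
4. One Keck allylation supplies both (S)-carbinols. The A-ring is built from resorcinol by Ir-borylation. Ring order: arene A (steps 7–9), THP (step 11), chalcone enone (step 18).

Assumptions:
- (R)-BINOL/Ti gives the (S)-carbinol in Step 4; if not, use (S)-BINOL.
- All phenols are carried as MOM ethers, and the C3'-OH stays free.

---

**Step 1**
Reactants: 1 (4-iodophenol)
Product: 2 (1-iodo-4-(methoxymethoxy)benzene)
Conditions: MOMCl, i-Pr2NEt, CH2Cl2, 0 °C → rt
Reagents that add atoms: MOMCl, COCCl
Why: O-protection as a MOM ether, which survives the later organolithium, radical and Ti/Pd steps.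

**Step 2**
Reactants: 2; 3 (allyl alcohol)
Product: 4 (3-[4-(methoxymethoxy)phenyl]propanal)
Conditions: Pd(OAc)2, n-Bu4NCl, NaHCO3, DMF, 50 °C
Reagents that add atoms: none
Why: Jeffery-type Mizoroki–Heck; β-H elimination toward the carbinol carbon gives the enol, which tautomerises to the saturated aldehyde.

**Step 3**
Reactants: 2
Product: 5 (4-(methoxymethoxy)benzaldehyde)
Conditions: i-PrMgCl·LiCl, THF, −15 °C; then DMF, 0 °C
Reagents that add atoms: DMF, CN(C)C=O
Why: I/Mg exchange followed by Bouveault formylation.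

**Step 4**
Reactants: 4
Product: 6 ((3S)-1-[4-(methoxymethoxy)phenyl]hex-5-en-3-ol)
Conditions: allyl-SnBu3, (R)-BINOL (20 mol%), Ti(OiPr)4, 4 Å MS, CH2Cl2, −20 °C
Reagents that add atoms: allyltributylstannane, C=CC[Sn](CCCC)(CCCC)CCCC
Why: Keck asymmetric allylation; the chiral Ti–BINOL Lewis acid differentiates the aldehyde faces and sets C2 and C3' (S). This is the only source of absolute configuration for both carbinols, and 6 is used twice.

**Step 5**
Reactants: 6
Product: 7 ((4S)-4-hydroxy-6-[4-(methoxymethoxy)phenyl]hexan-2-one)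
Conditions: PdCl2 (10 mol%), CuCl, O2 (1 atm), DMF/H2O 7:1, rt
Reagents that add atoms: O2, O=O
Why: Tsuji–Wacker oxidation; the homoallylic OH directs Markovnikov oxidation to the methyl ketone, and the carbinol stereocentre is untouched.

**Step 6**
Reactants: 7; 5
Product: 8 ((1E,5S)-5-hydroxy-1,7-bis[4-(methoxymethoxy)phenyl]hept-1-en-3-one)
Conditions: Ba(OH)2·8H2O, MeOH, 0 °C → rt
Reagents that add atoms: none
Why: Claisen–Schmidt condensation on the methyl side gives the E-enone; the mild base is chosen to avoid retro-aldol or dehydration at the β-hydroxy centre.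

**Step 7**
Reactants: 9 (resorcinol)
Product: 10 (1,3-bis(methoxymethoxy)benzene)
Conditions: MOMCl (2.2 equiv), i-Pr2NEt, CH2Cl2, 0 °C → rt
Reagents that add atoms: MOMCl, COCCl
Why: Protection of both phenols; MOM also serves as a directing group later.

**Step 8**
Reactants: 10
Product: 11 (3,5-bis(methoxymethoxy)phenol)
Conditions: [Ir(OMe)(cod)]2 (1.5 mol%), dtbpy, HBpin, THF, 80 °C; then H2O2, aq. NaOH, 0 °C
Reagents that add atoms: hydrogen peroxide (supplies the phenolic O), OO
Why: Sterically controlled Ir-catalysed C–H borylation occurs at C5, meta to both oxygens, which cannot be reached by electrophilic substitution; oxidative deborylation then gives the phloroglucinol-type 1,3,5-trioxygenated pattern.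

**Step 9**
Reactants: 11
Product: 12 (1-methoxy-3,5-bis(methoxymethoxy)benzene)
Conditions: MeI, K2CO3, acetone, 55 °C
Reagents that add atoms: MeI, CI
Why: O-methylation installs the future 6'-OMe of the chalcone ring.

**Step 10 (key step)**
Reactants: 8; 13 (1,3-dioxolane); 5
Product: 14 (aldol adduct Ar'CH(OH)–CH[CH(Ar)–dioxolanyl]–C(=O)–CH2–CH(OH)R; C2 (S), other centres as a mixture)
Conditions: Et3B (2 equiv), air (syringe), 13 (40 equiv), 5 (1.5 equiv), CH2Cl2/hexane, −40 → 0 °C
Reagents that add atoms: none
Why: Proposed new method: Et• from Et3B/O2 abstracts the acetal C–H of 13. The nucleophilic dioxolan-2-yl radical adds regioselectively to the β-carbon (C7') of the aryl enone 8 (polarity-matched, no allyl-radical regiochemistry problem), forming the C7'–C6' bond. The α-keto radical at C5 is captured by Et3B (SH2 at boron) to give a boron enolate, which undergoes Zimmerman–Traxler aldol with 5 to form C5–C6. The closest known chemistry is the Et3B-mediated radical conjugate addition/boron-enolate aldol tandem of alkyl radicals with enones, extended here to dioxolanyl radicals and a free hydroxy-enone. C7' is set here with modest diastereocontrol; C5 and C6 are equilibrated in Step 11.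

**Step 11**
Reactants: 14
Product: 15 ((2S,5R,6S,7'S)-THP-4-one, all-equatorial)
Conditions: CSA (10 mol%), 4 Å MS, CH2Cl2, 23 °C; chromatographic separation of the C7' diastereomers
Reagents that add atoms: none
Why: The p-alkoxybenzylic C6–OH ionises (or dehydrates and undergoes oxa-Michael), and the C2–OH closes the ring; reversible benzylic C–O formation and C5 enolisation funnel the product to the all-equatorial 2,6-cis, 5,6-trans THP-4-one, so C6 and C5 are set thermodynamically while C2 is retained.

**Step 12**
Reactants: 15; 12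
Product: 16 (tertiary 4-aryl-THP-4-ol, C4 epimers)
Conditions: 12, s-BuLi, THF, −78 → −40 °C; CeCl3 (1.6 equiv); then 15, −78 → 0 °C
Reagents that add atoms: none
Why: Directed ortho-metalation occurs at the C–H flanked by the two MOM ethers; the organocerium adds 1,2 to the enolisable ketone without enolisation.

**Step 13**
Reactants: 16
Product: 17 ((2S,4R,5R,6S,7'S)-4-aryl-THP, C4–H)
Conditions: Et3SiH (10 equiv), TFA (2 equiv), CH2Cl2, −40 → −10 °C
Reagents that add atoms: none (hydride only)
Why: Ionic deoxygenation through the tertiary benzylic cation, which is strongly stabilised by the three ring oxygens; axial hydride delivery puts the aryl group equatorial, cis to C2 and C6 and trans to C5 (sets C4).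

**Step 14**
Reactants: 17
Product: 18 (aldehyde)
Conditions: TMSOTf, 2,4,6-collidine, CH2Cl2, 0 °C; then H2O
Reagents that add atoms: water, O
Why: Fujioka-type neutral acetal deprotection avoids strong acid or base, which would epimerise the α-aryl aldehyde at C7'.

**Step 15**
Reactants: 18
Product: 19 (C7'-vinyl THP)
Conditions: Ph3P=CH2 (1.2 equiv, salt-free), THF, −78 → 0 °C
Reagents that add atoms: methylenetriphenylphosphorane, C=P(c1ccccc1)(c1ccccc1)c1ccccc1
Why: Wittig methylenation gives the terminal alkene needed for metathesis, with no change at C7'.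

**Step 16**
Reactants: 19; 6 (3 equiv)
Product: 20 (MOM-protected seco-precursor)
Conditions: Hoveyda–Grubbs II (5 mol%), CH2Cl2, 40 °C
Reagents that add atoms: none
Why: Cross-metathesis of two terminal alkenes gives the thermodynamic E-alkene (C5'=C6') and attaches the (3'S) carbinol unit without touching its stereocentre.

**Step 17**
Reactants: 5
Product: 21 ((E)-N-methoxy-N-methyl-3-[4-(methoxymethoxy)phenyl]acrylamide)
Conditions: (EtO)2P(O)CH2C(=O)N(OMe)Me, NaH, THF, 0 °C → rt
Reagents that add atoms: diethyl (N-methoxy-N-methylcarbamoylmethyl)phosphonate, CCOP(=O)(CC(=O)N(C)OC)OCC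
Why: Horner–Wadsworth–Emmons olefination gives the E-acceptor, and the Weinreb amide stops the organolithium addition at the ketone.

**Step 18**
Reactants: 20; 21
Product: 22 (fully MOM-protected target)
Conditions: s-BuLi (3.5 equiv), TMEDA, THF, −78 → −40 °C; then 21 (2 equiv), −78 → 0 °C
Reagents that add atoms: none
Why: Directed ortho-lithiation at the remaining C–H flanked by OMe and OMOM (both such positions are equivalent by symmetry), then acylation with the vinylogous Weinreb amide gives the (E)-chalcone; the extra equivalent of base covers the free C3'-OH.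

**Step 19**
Reactants: 22
Product: 23 (target)
Conditions: 3 M HCl, THF/MeOH, 35 °C
Reagents that add atoms: none
Why: Acidolysis of all seven MOM acetals gives the free phenols; the stereocentres and both E-alkenes are not involved.

---

## Compound list
| No. | Name | SMILES | Role |
|---|---|---|---|
| 1 | 4-iodophenol | Oc1ccc(I)cc1 | starting material |
| 2 | 1-iodo-4-(methoxymethoxy)benzene | COCOc1ccc(I)cc1 | intermediate |
| 3 | allyl alcohol | C=CCO | starting material |
| 4 | 3-[4-(methoxymethoxy)phenyl]propanal | COCOc1ccc(CCC=O)cc1 | intermediate |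
| 5 | 4-(methoxymethoxy)benzaldehyde | COCOc1ccc(C=O)cc1 | intermediate |
| 6 | (3S)-1-[4-(methoxymethoxy)phenyl]hex-5-en-3-ol | COCOc1ccc(CC[C@H](O)CC=C)cc1 | intermediate |
| 7 | (4S)-4-hydroxy-6-[4-(methoxymethoxy)phenyl]hexan-2-one | COCOc1ccc(CC[C@H](O)CC(C)=O)cc1 | intermediate |
| 8 | (1E,5S)-5-hydroxy-1,7-bis[4-(methoxymethoxy)phenyl]hept-1-en-3-one | COCOc1ccc(/C=C/C(=O)C[C@@H](O)CCc2ccc(OCOC)cc2)cc1 | intermediate |
| 9 | resorcinol | Oc1cccc(O)c1 | starting material |
| 10 | 1,3-bis(methoxymethoxy)benzene | COCOc1cccc(OCOC)c1 | intermediate |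
| 11 | 3,5-bis(methoxymethoxy)phenol | COCOc1cc(O)cc(OCOC)c1 | intermediate |
| 12 | 1-methoxy-3,5-bis(methoxymethoxy)benzene | COc1cc(OCOC)cc(OCOC)c1 | intermediate |
| 13 | 1,3-dioxolane | C1COCO1 | starting material |
| 14 | aldol adduct (C2 S; other centres as a mixture) | COCOc1ccc(cc1)C(O)C(C(c1ccc(OCOC)cc1)C1OCCO1)C(=O)C[C@@H](O)CCc1ccc(OCOC)cc1 | intermediate |
| 15 | (2S,5R,6S,7'S)-THP-4-one with dioxolanyl side chain | O=C1C[C@H](CCc2ccc(OCOC)cc2)O[C@H](c2ccc(OCOC)cc2)[C@H]1[C@H](C1OCCO1)c1ccc(OCOC)cc1 | intermediate |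
| 16 | 4-aryl-THP-4-ol (C4 epimers) | OC1(c2c(OCOC)cc(OC)cc2OCOC)C[C@H](CCc2ccc(OCOC)cc2)O[C@H](c2ccc(OCOC)cc2)[C@H]1[C@H](C1OCCO1)c1ccc(OCOC)cc1 | intermediate |
| 17 | (2S,4R,5R,6S,7'S)-4-aryl-THP, dioxolane | COc1cc(OCOC)c([C@@H]2C[C@H](CCc3ccc(OCOC)cc3)O[C@H](c3ccc(OCOC)cc3)[C@H]2[C@H](C2OCCO2)c2ccc(OCOC)cc2)c(OCOC)c1 | intermediate |
| 18 | aldehyde | COc1cc(OCOC)c([C@@H]2C[C@H](CCc3ccc(OCOC)cc3)O[C@H](c3ccc(OCOC)cc3)[C@H]2[C@H](C=O)c2ccc(OCOC)cc2)c(OCOC)c1 | intermediate |
| 19 | C7'-vinyl THP | COc1cc(OCOC)c([C@@H]2C[C@H](CCc3ccc(OCOC)cc3)O[C@H](c3ccc(OCOC)cc3)[C@H]2[C@H](C=C)c2ccc(OCOC)cc2)c(OCOC)c1 | intermediate |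
| 20 | cross-metathesis product | COc1cc(OCOC)c([C@@H]2C[C@H](CCc3ccc(OCOC)cc3)O[C@H](c3ccc(OCOC)cc3)[C@H]2[C@H](/C=C/C[C@@H](O)CCc2ccc(OCOC)cc2)c2ccc(OCOC)cc2)c(OCOC)c1 | intermediate |
| 21 | (E)-N-methoxy-N-methyl-3-[4-(methoxymethoxy)phenyl]acrylamide | COCOc1ccc(/C=C/C(=O)N(C)OC)cc1 | intermediate |
| 22 | hepta-MOM-protected target | COc1cc(OCOC)c([C@@H]2C[C@H](CCc3ccc(OCOC)cc3)O[C@H](c3ccc(OCOC)cc3)[C@H]2[C@H](/C=C/C[C@@H](O)CCc2ccc(OCOC)cc2)c2ccc(OCOC)cc2)c(OCOC)c1C(=O)/C=C/c1ccc(OCOC)cc1 | intermediate |
| 23 | target | COc1cc(O)c([C@@H]2C[C@H](CCc3ccc(O)cc3)O[C@H](c3ccc(O)cc3)[C@H]2[C@H](/C=C/C[C@@H](O)CCc2ccc(O)cc2)c2ccc(O)cc2)c(O)c1C(=O)/C=C/c1ccc(O)cc1 | target |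

**Total steps:** 19. **Longest linear sequence:** 14 (1→2→4→6→7→8→14→15→16→17→18→19→20→22→23, counting reactions, not compounds).

## Three steps most likely to fail
1. **Step 10 (three-component radical/aldol).** Diastereocontrol at C7' is expected to be only about 1:1, and the free hydroxyl may interfere. Fallback: a polar, catalyst-controlled route in which Rh/chiral-diene-catalysed 1,4-addition of potassium vinyltrifluoroborate to 8 is followed by aldol trapping with 5; this sets C7' by ligand and installs the vinyl group directly, which would delete Steps 14–15.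
2. **Step 12 (aryl-cerium addition to the hindered ketone, and lithiation regiochemistry).** Fallback: form the C3=C4 enol triflate of 15 (LiHMDS, PhNTf2), do a Suzuki coupling with the A-ring aryl boronate made from 12, then hydrogenate the ring alkene to set C4.
3. **Step 14 (C7' epimerisation of the α-aryl aldehyde, or MOM cleavage by TMSOTf).** Fallback: unveil the aldehyde and methylenate in the same pot with non-basic Takai–Lombardo conditions (Zn/CH2Br2/TiCl4), so the aldehyde is never exposed to base or strong acid.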